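**Retrosynthetic overview**
- The route rests on the 1,2-dione: one carbonyl carbon carries the 4-methoxyphenyl ring, the other sits on C6 of the chromene benzene ring, ortho to the C5 hydroxyl. This unit is C3, C4 and O1 of an isoflavone from which C2 has been cut out.
- The 2,2-dimethyl-2H-pyran ring (C4–C4a and O1–C2 bonds) is removed first, as prenal, from a 2,4-dihydroxy-5-methoxyphenyl 4-methoxyphenyl 1,2-dione, so that no chromene alkene meets thallium or ozone.
- The dione is traced to 7-acetoxy-6-methoxy-3-(4-methoxyphenyl)chromen-4-one by ozonolytic cleavage of C2=C3, with C2 leaving as formate.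
- The isoflavone comes from a 2'-hydroxychalcone by oxidative 1,2-shift of the 4-methoxyphenyl ring from Cβ to Cα with Tl(NO3)3, then acid closure of the pyranone ring. The chalcone comes from a MOM-protected acetophenone and 4-methoxybenzaldehyde.
- Ring order: the chromen-4-one ring is closed first and later opened again; the 2H-pyran ring is closed last.

Key step: step 3

Assumption: 1-(2,4-dihydroxy-5-methoxyphenyl)ethanone is taken as a catalogue compound, and its chelated 2-hydroxyl is carried unprotected through the thallium step, as is usual for 2'-hydroxychalcones.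

**Step 1**
Reactants: 1 1-(2,4-dihydroxy-5-methoxyphenyl)ethanone
Product: 2 1-[2-hydroxy-5-methoxy-4-(methoxymethoxy)phenyl]ethanone
Conditions: MOMCl (1.1 equiv), K2CO3, acetone, 0 °C to rt
Reagents that add atoms: chloromethyl methyl ether (MOMCl), COCCl
Why: Williamson-type O-alkylation in which the 2-hydroxyl, hydrogen-bonded to the acetyl carbonyl, is much less acidic and nucleophilic than the 4-hydroxyl, so carbonate base should etherify the 4-oxygen only and mask the phenol that would otherwise slow the aldol step and be oxidised by trivalent thallium.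

**Step 2**
Reactants: 2 1-[2-hydroxy-5-methoxy-4-(methoxymethoxy)phenyl]ethanone; 3 4-methoxybenzaldehyde
Product: 4 (E)-1-[2-hydroxy-5-methoxy-4-(methoxymethoxy)phenyl]-3-(4-methoxyphenyl)prop-2-en-1-one
Conditions: KOH (50% aq), EtOH, 0 °C to rt; AcOH to pH 6–7
Reagents that add atoms: none
Why: Claisen–Schmidt condensation (crossed aldol addition, then E1cB dehydration) of the methyl ketone enolate with a non-enolisable aldehyde, in which the conjugated (E)-enone is the thermodynamic product and the MOM acetal is inert to hydroxide.

**Step 3**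
Reactants: 4 (E)-1-[2-hydroxy-5-methoxy-4-(methoxymethoxy)phenyl]-3-(4-methoxyphenyl)prop-2-en-1-one
Product: 6 7-hydroxy-6-methoxy-3-(4-methoxyphenyl)-4H-chromen-4-one (afrormosin), via dimethyl acetal 5 (not isolated)
Conditions: Tl(NO3)3·3H2O (1.1 equiv), MeOH–HC(OMe)3 (3:1), rt; filter off TlNO3; then 10% aq HCl, MeOH, 60 °C
Reagents that add atoms: methanol, CO (its two methoxy groups are carried only by intermediate 5 and leave again on ring closure, so no reagent atom other than hydrogen stays in 6)
Why: Oxythallation of the enone by Tl(NO3)3 (trivalent thallium) should place thallium on Cα and methanol on the benzylic Cβ, after which the 4-methoxyphenyl ring shifts from Cβ to Cα through a bridged phenonium ion as monovalent thallium departs and the methoxycarbenium ion left at Cβ is trapped by methanol as dimethyl acetal 5. This is the known thallium trinitrate oxidative rearrangement of 2'-hydroxychalcones to 1-(2-hydroxyaryl)-2-aryl-3,3-dimethoxypropan-1-ones, which copies isoflavone biosynthesis and which hypervalent iodine reagents such as PhI(OH)OTs also effect. On warming with HCl the acetal ionises to the methoxycarbenium ion, the 2'-hydroxyl adds to it in a 6-exo-trig closure (new O–C bond), loss of the second methanol across C2–C3 gives the chromen-4-one, and the same acid cleaves the MOM acetal. No stereocentre remains, because the racemic α-centre of 5 becomes sp2. The step needs aryl migration in preference to aroyl migration or aurone-forming attack of the phenol, which the para-methoxy group secures by stabilising the phenonium ion and by directing methanol to Cβ. It also needs the oxidant to spare the electron-rich ketone ring, which the acyl group, the hydrogen-bonded 2'-hydroxyl and the MOM cap on the 4'-oxygen should provide.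

**Step 4**
Reactants: 6 7-hydroxy-6-methoxy-3-(4-methoxyphenyl)-4H-chromen-4-one (afrormosin)
Product: 7 6-methoxy-3-(4-methoxyphenyl)-4-oxo-4H-chromen-7-yl acetate
Conditions: Ac2O, pyridine, DMAP (cat.), rt
Reagents that add atoms: acetic anhydride, CC(=O)OC(C)=O
Why: Pyridine-mediated O-acetylation (nucleophilic acyl substitution) of the only free hydroxyl, which lowers the electron density of the phenolic ring before ozone is applied, improves solubility in dichloromethane and gives an ester that is removed together with the formate in step 6.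

**Step 5**
Reactants: 7 6-methoxy-3-(4-methoxyphenyl)-4-oxo-4H-chromen-7-yl acetate
Product: 9 5-(acetyloxy)-4-methoxy-2-[(4-methoxyphenyl)(oxo)acetyl]phenyl formate, via ozonide 8 (not isolated)
Conditions: O3/O2, CH2Cl2, −78 °C, Sudan Red 7B end point; then Me2S, −78 °C to rt
Reagents that add atoms: ozone, [O-][O+]=O
Why: Criegee ozonolysis, in which the C2=C3 enol-ether double bond is the only non-aromatic alkene and should add ozone faster than the benzene rings when the feed is stopped at the indicator end point, after which Me2S reduces the ozonide so that C3 becomes the second ketone of the 1,2-dione and C2 is left as an aryl formate on the former ring oxygen.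

**Step 6**
Reactants: 9 5-(acetyloxy)-4-methoxy-2-[(4-methoxyphenyl)(oxo)acetyl]phenyl formate
Product: 10 1-(2,4-dihydroxy-5-methoxyphenyl)-2-(4-methoxyphenyl)ethane-1,2-dione
Conditions: K2CO3 (2 equiv), MeOH, 0 °C, N2; then 1 M HCl to pH 4
Reagents that add atoms: none
Why: Base-catalysed transesterification (methanolysis) of two activated aryl esters, which should exchange with methanol at 0 °C, well below the conditions under which methoxide adds to a 1,2-dione (benzilic ester rearrangement).

**Step 7**
Reactants: 10 1-(2,4-dihydroxy-5-methoxyphenyl)-2-(4-methoxyphenyl)ethane-1,2-dione; 11 3-methylbut-2-enal (prenal)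
Product: 13 dielsianone [1-(5-hydroxy-8-methoxy-2,2-dimethyl-2H-chromen-6-yl)-2-(4-methoxyphenyl)ethane-1,2-dione], via o-quinone methide 12 (not isolated)
Conditions: prenal (3 equiv), pyridine, 120 °C (sealed tube), N2
Reagents that add atoms: none
Why: Pyridine-mediated chromenylation (formal [3+3] annulation), in which Knoevenagel-type aldol condensation of prenal at C3, the only ring carbon ortho to both hydroxyls because C5 is blocked by methoxyl, gives o-quinone methide 12, whose oxa-6π-electrocyclisation closes the 2,2-dimethyl-2H-pyran ring through the free 4-oxygen while the 2-hydroxyl stays hydrogen-bonded to the dione carbonyl.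

**Compound list**
1 | 1-(2,4-dihydroxy-5-methoxyphenyl)ethanone | COc1cc(C(C)=O)c(O)cc1O | starting material
2 | 1-[2-hydroxy-5-methoxy-4-(methoxymethoxy)phenyl]ethanone | COCOc1cc(O)c(cc1OC)C(C)=O | intermediate
3 | 4-methoxybenzaldehyde | COc1ccc(C=O)cc1 | starting material
4 | (E)-1-[2-hydroxy-5-methoxy-4-(methoxymethoxy)phenyl]-3-(4-methoxyphenyl)prop-2-en-1-one | COCOc1cc(O)c(cc1OC)C(=O)/C=C/c1ccc(OC)cc1 | intermediate
5 | dimethyl acetal, formed in the flask: rac-1-[2-hydroxy-5-methoxy-4-(methoxymethoxy)phenyl]-3,3-dimethoxy-2-(4-methoxyphenyl)propan-1-one | COCOc1cc(O)c(cc1OC)C(=O)C(c1ccc(OC)cc1)C(OC)OC | intermediate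
6 | 7-hydroxy-6-methoxy-3-(4-methoxyphenyl)-4H-chromen-4-one (afrormosin) | COc1ccc(cc1)C1=COc2cc(O)c(OC)cc2C1=O | intermediate
7 | 6-methoxy-3-(4-methoxyphenyl)-4-oxo-4H-chromen-7-yl acetate | COc1ccc(cc1)C1=COc2cc(OC(C)=O)c(OC)cc2C1=O | intermediate
8 | ozonide, formed in the flask: racemic bicyclic 1,2,4-trioxolane in which former C2 and C3 of 7 are joined by an –O– bridge and an –O–O– bridge (bridgehead configuration fixed by the bicycle) | COc1ccc(cc1)C12OOC(O1)Oc1cc(OC(C)=O)c(OC)cc1C2=O | intermediate
9 | 5-(acetyloxy)-4-methoxy-2-[(4-methoxyphenyl)(oxo)acetyl]phenyl formate | COc1ccc(cc1)C(=O)C(=O)c1cc(OC)c(OC(C)=O)cc1OC=O | intermediate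
10 | 1-(2,4-dihydroxy-5-methoxyphenyl)-2-(4-methoxyphenyl)ethane-1,2-dione | COc1ccc(cc1)C(=O)C(=O)c1cc(OC)c(O)cc1O | intermediate
11 | 3-methylbut-2-enal (prenal) | CC(C)=CC=O | starting material
12 | o-quinone methide, formed in the flask: 1-[(3Z)-2-hydroxy-5-methoxy-3-(3-methylbut-2-en-1-ylidene)-4-oxocyclohexa-1,5-dien-1-yl]-2-(4-methoxyphenyl)ethane-1,2-dione | COc1ccc(cc1)C(=O)C(=O)C1=C(O)/C(=C/C=C(C)C)C(=O)C(OC)=C1 | intermediate
13 | dielsianone, 1-(5-hydroxy-8-methoxy-2,2-dimethyl-2H-chromen-6-yl)-2-(4-methoxyphenyl)ethane-1,2-dione (achiral) | COc1ccc(C(=O)C(=O)c2cc(OC)c3c(c2O)C=CC(C)(C)O3)cc1 | target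

**Step count**
Total steps: 7. Longest linear sequence: 7 steps (1 to 13).

**Steps most likely to fail**

Step 3 (key step). What may go wrong: oxidation of the electron-rich ketone ring by trivalent thallium (its 2'-hydroxyl is para to the 5'-methoxyl), or attack of the phenol oxygen on the thallated enone in competition with aryl migration. The fallback sets out from 2 and replaces the aryl shift by a cross-coupling. Condensation of 2 with N,N-dimethylformamide dimethyl acetal (toluene, 90 °C) should give the enaminone (E)-3-(dimethylamino)-1-[2-hydroxy-5-methoxy-4-(methoxymethoxy)phenyl]prop-2-en-1-one F1. Iodine in CHCl3–pyridine at rt should cyclise it, with loss of dimethylamine, to 3-iodo-6-methoxy-7-(methoxymethoxy)-4H-chromen-4-one F2. Suzuki–Miyaura coupling with 4-methoxyphenylboronic acid (Pd(PPh3)4, Na2CO3, DME–H2O, 80 °C) should give 6-methoxy-7-(methoxymethoxy)-3-(4-methoxyphenyl)-4H-chromen-4-one F3. HCl in methanol then removes the MOM group, and the route is rejoined at 6.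

Step 5. What may go wrong: over-oxidation of the aromatic rings by ozone, or anomalous fragmentation of the α-keto peroxide with cleavage of the C3–C4 bond. The fallback sets out from 6 and removes C2 by hydrolysis instead of oxidation. Aqueous KOH in ethanol at reflux under nitrogen should open the pyranone by conjugate addition of hydroxide at C2 and retro-Claisen loss of formate, giving the deoxybenzoin 1-(2,4-dihydroxy-5-methoxyphenyl)-2-(4-methoxyphenyl)ethanone F4. Ac2O–pyridine at rt should give 4-methoxy-6-[(4-methoxyphenyl)acetyl]-1,3-phenylene diacetate F5. Riley oxidation of the doubly activated methylene with SeO2 in dioxane at reflux should give 4-methoxy-6-[(4-methoxyphenyl)(oxo)acetyl]-1,3-phenylene diacetate F6. K2CO3 in methanol at 0 °C then removes both acetates, and the route is rejoined at 10.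

Step 7. What may go wrong: slow C-alkylation of the acyl-deactivated ring, so that self-condensation of prenal or its addition to the 1,2-dione takes over. The fallback sets out from 10 and builds the pyran ring by a sigmatropic route. O-Alkylation of the non-chelated 4-hydroxyl with 3-chloro-3-methylbut-1-yne (K2CO3, KI, CuI cat., acetone, reflux) should give 1-{2-hydroxy-5-methoxy-4-[(2-methylbut-3-yn-2-yl)oxy]phenyl}-2-(4-methoxyphenyl)ethane-1,2-dione F7. Heating in N,N-diethylaniline at 180 °C should bring about aryl propargyl Claisen rearrangement to C3 (the only free ortho position), a [1,5]-hydrogen shift and oxa-6π-electrocyclisation, and the route is rejoined at 13.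

**Further compounds**
F1 | step 3 | (E)-3-(dimethylamino)-1-[2-hydroxy-5-methoxy-4-(methoxymethoxy)phenyl]prop-2-en-1-one | COCOc1cc(O)c(cc1OC)C(=O)/C=C/N(C)C
F2 | step 3 | 3-iodo-6-methoxy-7-(methoxymethoxy)-4H-chromen-4-one | COCOc1cc2OC=C(I)C(=O)c2cc1OC
F3 | step 3 | 6-methoxy-7-(methoxymethoxy)-3-(4-methoxyphenyl)-4H-chromen-4-one | COCOc1cc2OC=C(c3ccc(OC)cc3)C(=O)c2cc1OC
F4 | step 5 | 1-(2,4-dihydroxy-5-methoxyphenyl)-2-(4-methoxyphenyl)ethanone | COc1ccc(CC(=O)c2cc(OC)c(O)cc2O)cc1
F5 | step 5 | 4-methoxy-6-[(4-methoxyphenyl)acetyl]-1,3-phenylene diacetate | COc1ccc(CC(=O)c2cc(OC)c(OC(C)=O)cc2OC(C)=O)cc1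
F6 | step 5 | 4-methoxy-6-[(4-methoxyphenyl)(oxo)acetyl]-1,3-phenylene diacetate | COc1ccc(cc1)C(=O)C(=O)c1cc(OC)c(OC(C)=O)cc1OC(C)=O
F7 | step 7 | 1-{2-hydroxy-5-methoxy-4-[(2-methylbut-3-yn-2-yl)oxy]phenyl}-2-(4-methoxyphenyl)ethane-1,2-dione | COc1ccc(cc1)C(=O)C(=O)c1cc(OC)c(OC(C)(C)C#C)cc1O
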